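## The problem

Target 16 is a diarylheptanoid whose seven-carbon chain is tied into a single tetrahydropyran. O1 joins C2, which carries the 2-(4-hydroxy-3-methoxyphenyl)ethyl arm (ring A), to C6, which carries the 3,4-dihydroxy-5-methoxyphenyl group (ring B) directly, and C4 bears a free hydroxyl. The descriptors 2S,4R,6S place all three substituents on one face, so the chair is all-equatorial and 16 is the most stable of its diastereomers. With O1–C6 opened in thought, the oxygens on C2 and C4 form a 1,3-anti diol, 3S,5S in heptane numbering (heptane C3, C5 and C7 are ring atoms C2, C4 and C6). These two carbinol centres have no neighbour to lean on and must come from a chiral catalyst or reagent. C6 is benzylic and ionisable, so it can be left to the control of the other two. The chain is almost symmetric, oxygenated at C3 and C5 like a reduced curcuminoid, and its aryl ends differ by one phenolic oxygen, so chain construction reduces to an unsymmetrical 1,7-diaryl-3,5-dioxygenated heptane. Three phenols must be told apart, two of them neighbours on ring B; the free catechol will not tolerate oxidants or aerated base, and C6–O1 is a p-hydroxybenzylic ether that strong acid ionises and an active hydrogenolysis catalyst may cut. The enabling feature is that C6 sits on ring B para to the O4 hydroxyl, which is flanked by oxygen substituents on both sides: O1–C6 is therefore the formal 1,6-adduct of an alcohol to a p-quinone methide, and that quinone methide lies two electrons away from a plain benzylic CH2 group.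

## Retrosynthesis

**From 16 to 15.** No skeletal bond is cut, only the two O–CH2Ph bonds on O4 of ring A and O3 of ring B. Benzyl is preferred to silyl or acetal groups because it leaves under neutral, non-oxidising conditions. A fresh catechol and the acid-labile C6–O1 bond both need that, and the same two ethers also have a task in the key step. The simplification is small. The forward step must cleave two aryl benzyl ethers faster than the ring C6–O1 bond.

**From 15 through 14 to 13.** The O1–C6 bond is cut.
- Cutting O1–C2 instead would leave a benzylic carbinol stereocentre on a very electron-rich ring in the precursor and would need a carbonyl or leaving group at C2.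
- Cutting ring C–C bonds (C2–C3, or C3–C4 together with C4–C5) leads to a C4 ketone and a later reduction.
- The chosen cut removes the ring, the C6 stereocentre and the C6 oxygen function together: 13 is an open-chain diol with a CH2 group at heptane C7.

The forward reaction must oxidise one aromatic ring of two, use the distal hydroxyl, and deliver the 2,6-cis ether. To make this firmer the step is split in the flask: oxidation to quinone methide 14, removal of the oxidant, then acid-catalysed closure under equilibrating conditions. The regenerated phenol of 15 then meets little oxidant, and stray isomers are funnelled to the all-equatorial product.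

**From 13 through 12 to 11.** The two carbinol C–H bonds at heptane C3 and C5 are cut, and the temporary methoxymethyl group on O4 of ring B is put back. Stepwise options (an asymmetric aldol reaction followed by a directed reduction, or allylation and epoxide chemistry) set the centres one at a time and cost more steps. The near-symmetry of the chain invites one catalyst to set both. Diketone 11 is achiral, so all absolute stereochemistry is bought in one operation. The catalyst must reduce both carbonyls in the same sense, which gives the anti diol, and must leave the benzyl ethers alone.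

**From 11 to 2 and 8 (through 9 and 10).** The heptane C4–C5 bond is cut.
- The mirror cut at C3–C4 would need a ring B methyl ketone and a ring A acid, both of which would have to be made.
- The chosen cut uses ketone 2, in which ring A and C1–C4 are already assembled.
- A cut at C6–C7 (alkylation of a diketone dianion) needs a labile benzylic halide and is held in reserve.

The forward step needs clean kinetic enolisation of 2 at its methyl group (10) and C-acylation by an activated form of acid 8 (9). This is why the ring B phenol must be masked at this stage.

**From 8 through 7 to 5 and 6.** The heptane C6–C7 bond is cut as the C=C bond of cinnamic acid 7, which splits into aldehyde 5 and malonic acid 6. The formyl carbon of 5 becomes C7, the carbon that is oxidised in the key step. The condensation is routine for trialkoxybenzaldehydes. The only demand is that saturation of 7 spares the benzyl ether, which excludes heterogeneous palladium.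

**From 5 through 4 to 3, and from 2 to 1.** Only O–C bonds are cut. The two neighbouring phenols of 3 are distinguished by the formyl group, which makes the para O4–H the more acidic. O4 therefore takes the temporary acetal first (4), and O3 then takes the permanent benzyl group (5). The methoxymethyl group tolerates base, enolates and hydrogenation, and leaves under mild acid without touching benzyl ethers. Ketone 2 is the benzyl ether of commercial 1.

## Roads not taken

**Alternative 1:** The cut falls on C3–C4 and C4–C5, the two ring bonds flanking a C4 carbonyl masked as a dithiane, and the key step would give A1.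

*Forward step.* Lithiated silyl dithiane A4 opens aryl epoxide A2 at its CH2 terminus. HMPA then sets off a 1,4-Brook shift of silicon to the benzylic alkoxide, and the relocated carbanion opens alkyl epoxide A3, all in one flask.

*Merits.* Three components are joined at once. C2 and C6 are fixed independently by two enantiopure epoxides, and the silyl shift differentiates the two carbinols without extra steps.

*Weak points.*
- In A1 the alkyl carbinol is R, opposite to C2 of 16, so the ring would be closed by displacing a sulfonate on that carbon with the C6 oxygen, with inversion.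
- A2 is a trialkoxystyrene oxide, prone to attack at the benzylic carbon and to lithium-promoted rearrangement.
- Each epoxide needs its own asymmetric preparation.
- After A1 there remain sulfonylation, closure, dithiane hydrolysis in the presence of three electron-rich rings, carbonyl reduction, and a hydrogenolysis that traces of sulfur can poison.

*Comparison.* This road is more convergent and more certain at C6, and it would be the better choice if a 2,6-trans or C4-epimeric analogue were wanted. The chosen plan sets against this one catalytic step for both reagent-controlled centres, no redox detour at C4, and nine steps in all.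

**Alternative 2:** The cut is C2–C3, and the key step would give tetrahydropyranone A5.

*Forward step.* β-Hydroxy acid A7 and aldehyde A8 are condensed, and the ester carbonyl is methylenated with Cp2TiMe2 to give enol acetal A6. Me2AlCl then ionises the acetal C–O bond of A6, and the aluminium enolate carbon recombines with the oxocarbenium carbon.

*Merits.* The chair-like recombination is a dependable source of 2,6-cis rings. Only the C6 carbinol of A7 has to be bought by asymmetric synthesis. A small hydride should turn A5 into the equatorial alcohol.

*Weak points.*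
- In A6 the O1–C6 bond is a trialkoxybenzylic C–O bond, and the Lewis acid must ionise the acetal carbon in preference to it. Benzylic ionisation would scramble C6 or fragment the ring.
- Stoichiometric titanium and aluminium reagents are needed.
- A7 comes from an acetate-type aldol reaction or a keto ester hydrogenation.
- Reduction and deprotection still follow.

*Comparison.* The stereochemical relay is at least as well supported as the one proposed here. The chosen plan keeps C4 at the alcohol level throughout, uses no stoichiometric organometallic reagent, and turns the benzylic lability that endangers A6 into the bond-forming principle.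

**Alternative 3:** The cut is O1–C2, and the key step would give acetate A9.

*Forward step.* BiBr3 and Et3SiH convert δ-silyloxy ketone A10 into a cyclic oxocarbenium ion, by attack of the C6 oxygen on the C2 carbonyl, and reduce it by axial hydride delivery.

*Merits.* The catalyst is mild, the 2,6-cis outcome is reliable, no oxidant is present near phenols, and the road shares ketone 2, whose carbonyl becomes C2.

*Weak points.*
- A10 has two stereocentres (C4 and C6, 1,3-anti) that must be set in separate operations: first in aldehyde A11, then in a methyl ketone aldol reaction of 2, where induction by a β-silyloxy group is modest.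
- A10 is a β-acetoxy ketone that can eliminate.
- Its benzylic silyl ether sits on a trialkoxyaryl ring, so the acid generated from BiBr3 may ionise it and the silane may reduce the cation to CH2.
- The silyl and acetyl groups add protecting-group steps.

*Comparison.* The ring closure itself is arguably better precedented for cis-2,6-tetrahydropyrans than the one chosen, and it is kinder to phenols. The chosen plan reaches its cyclisation precursor by a much shorter route, and its closure has no reductant present to intercept the benzylic cation.

Key step: step 8

Assumption: 11 is drawn as the diketo tautomer although it will be largely enolised, and 14 is drawn without double-bond geometry because both geometric isomers of its exocyclic C=C bond lead to the same product 15.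

## Route

Step 1
Reactants: 1 zingerone, 4-(4-hydroxy-3-methoxyphenyl)butan-2-one
Product: 2 4-[4-(benzyloxy)-3-methoxyphenyl]butan-2-one (O-benzylzingerone)
Conditions: BnBr, K2CO3, acetone, reflux
Reagents that add atoms: benzyl bromide, BrCc1ccccc1
Why: Williamson etherification of the only acidic O–H; K2CO3 is too weak to enolise the ketone, so C-alkylation is not expected. The benzyl ether later prevents ring A from forming a quinone methide of its own in step 8.

Step 2
Reactants: 3 5-hydroxyvanillin, 3,4-dihydroxy-5-methoxybenzaldehyde
Product: 4 3-hydroxy-5-methoxy-4-(methoxymethoxy)benzaldehyde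
Conditions: MOMCl (1.0 equiv), iPr2NEt (1.1 equiv), DMF, 0 °C
Reagents that add atoms: chloromethyl methyl ether, COCCl
Why: The O4–H is para to the formyl group and is the more acidic phenol, so one equivalent of amine ionises it selectively and the small, reactive chloromethyl ether caps it. This is the regioselective 4-O-alkylation known for 3,4-dihydroxybenzaldehydes.

Step 3
Reactants: 4 3-hydroxy-5-methoxy-4-(methoxymethoxy)benzaldehyde
Product: 5 3-(benzyloxy)-5-methoxy-4-(methoxymethoxy)benzaldehyde
Conditions: BnBr, K2CO3, DMF, rt
Reagents that add atoms: benzyl bromide, BrCc1ccccc1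
Why: Williamson etherification of the one remaining phenol; the acetal and the aldehyde are inert to carbonate.

Step 4
Reactants: 5 3-(benzyloxy)-5-methoxy-4-(methoxymethoxy)benzaldehyde; 6 malonic acid
Product: 7 (E)-3-[3-(benzyloxy)-5-methoxy-4-(methoxymethoxy)phenyl]prop-2-enoic acid
Conditions: pyridine, piperidine (cat.), 90 °C
Reagents that add atoms: none
Why: Knoevenagel–Doebner condensation with decarboxylation, routine for 3,4,5-trialkoxybenzaldehydes and E-selective. The pyridine-buffered medium is not acidic enough to touch the methoxymethyl ether.

Step 5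
Reactants: 7 (E)-3-[3-(benzyloxy)-5-methoxy-4-(methoxymethoxy)phenyl]prop-2-enoic acid
Product: 8 3-[3-(benzyloxy)-5-methoxy-4-(methoxymethoxy)phenyl]propanoic acid
Conditions: H2 (4 atm), RhCl(PPh3)3 (3 mol%), toluene/EtOH 1:1, 50 °C
Reagents that add atoms: none
Why: Homogeneous hydrogenation of a disubstituted cinnamic C=C bond. RhCl(PPh3)3 adds H2 to the olefin but offers no pathway for hydrogenolysis of aryl benzyl ethers, unlike Pd/C.

Step 6
Reactants: 8 3-[3-(benzyloxy)-5-methoxy-4-(methoxymethoxy)phenyl]propanoic acid; 2 4-[4-(benzyloxy)-3-methoxyphenyl]butan-2-one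
Product: 11 1-[4-(benzyloxy)-3-methoxyphenyl]-7-[3-(benzyloxy)-5-methoxy-4-(methoxymethoxy)phenyl]heptane-3,5-dione, via acylimidazole 9 (not isolated), via lithium enolate 10 (not isolated)
Conditions: 8, CDI (1.05 equiv), THF, rt; separately 2 (3.2 equiv), LiN(iPr)2 (3.1 equiv), THF, −78 °C; add 9 to 10, −78 to −20 °C; aq NH4Cl
Reagents that add atoms: 1,1'-carbonyldiimidazole, O=C(n1ccnc1)n1ccnc1 (imidazolyl group of 9 only); lithium diisopropylamide, [Li+].CC(C)[N-]C(C)C (lithium of 10 only)
Why: Claisen-type C-acylation of a kinetic lithium enolate by an N-acylimidazole, a known route to 1,3-diketones; LiN(iPr)2 at −78 °C deprotonates the methyl group of the 2-alkanone. One equivalent of 10 is consumed by the liberated imidazole and one by the acidic product, and the excess of the cheap ketone 2 is recovered.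

Step 7
Reactants: 11 1-[4-(benzyloxy)-3-methoxyphenyl]-7-[3-(benzyloxy)-5-methoxy-4-(methoxymethoxy)phenyl]heptane-3,5-dione
Product: 13 (3S,5S)-1-[4-(benzyloxy)-3-methoxyphenyl]-7-[3-(benzyloxy)-4-hydroxy-5-methoxyphenyl]heptane-3,5-diol, via methoxymethyl-protected diol 12 (not isolated)
Conditions: RuCl2[(S)-BINAP] (1 mol%), H2 (80 atm), MeOH/CH2Cl2, 50 °C; vent; conc. HCl (cat.), MeOH, 45 °C
Reagents that add atoms: none
Why: Noyori asymmetric hydrogenation of a chelating 1,3-diketone. The (S)-BINAP catalyst first gives the (S)-β-hydroxy ketone and then reduces the second carbonyl in the matched sense to the (3S,5S)-anti diol; mismatched material ends as the separable syn diol, which raises the enantiopurity of the anti product. Benzyl ethers are inert to the ruthenium catalyst, and acid-catalysed acetal exchange with methanol then frees the O4 phenol of ring B.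

Step 8
Reactants: 13 (3S,5S)-1-[4-(benzyloxy)-3-methoxyphenyl]-7-[3-(benzyloxy)-4-hydroxy-5-methoxyphenyl]heptane-3,5-diol
Product: 15 (2S,4R,6S)-2-{2-[4-(benzyloxy)-3-methoxyphenyl]ethyl}-6-[3-(benzyloxy)-4-hydroxy-5-methoxyphenyl]oxan-4-ol, via p-quinone methide 14 (not isolated)
Conditions: Ag2O (1.5 equiv), 4 Å MS, CH2Cl2 (0.01 M), rt, dark; filter through Celite; CSA (5 mol%), CH2Cl2, 0 °C to rt; aq NaHCO3
Reagents that add atoms: none
Why: Ag2O takes two electrons and two protons from the only free phenol of 13 (the O–H, then the C7–H para to it) and gives p-quinone methide 14 with metallic silver and water, the established response of 4-alkyl-2,6-dialkoxyphenols to Ag2O or DDQ. The hydroxyl on heptane C3 then adds to the exocyclic methide carbon C7 in an intramolecular oxa-1,6-conjugate addition, the known trapping mode of p-quinone methides by alcohols, and rearomatisation to the phenol drives formation of the O1–C6 bond. The single ring closes in the 6-exo-trig mode, the C7=C(aryl) bond lying outside the forming six-membered ring. The new centre C6 is governed by the two existing carbinol centres: in the chair-like transition state the arylethyl arm on C2 and the hydroxyl on C4 are both equatorial, which only the anti diol allows, and the planar quinone methide takes the third equatorial site, giving 6S. Site selectivity rests on the protecting groups, since ring A is a benzyl ether with no oxidisable O–H and the benzyl ether on O3 of ring B rules out an o-quinone; of the two hydroxyls the nearer one could only close an oxetane. The silver is filtered off before the acid is added so that the phenol regenerated in 15, which still has a benzylic C–H, meets as little oxidant as possible. Catalytic CSA completes the closure and reversibly re-ionises the p-hydroxybenzylic C–O bond, so that any 2,6-trans ether, water adduct or vinylphenol tautomer returns to the same cation and drains into the all-equatorial isomer.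

Step 9
Reactants: 15 (2S,4R,6S)-2-{2-[4-(benzyloxy)-3-methoxyphenyl]ethyl}-6-[3-(benzyloxy)-4-hydroxy-5-methoxyphenyl]oxan-4-ol
Product: 16 (2S,4R,6S)-2-(3,4-dihydroxy-5-methoxyphenyl)-6-[2-(4-hydroxy-3-methoxyphenyl)ethyl]oxan-4-ol (CNP0399218.1)
Conditions: H2 (1 atm), 10% Pd/C, EtOAc, rt
Reagents that add atoms: none
Why: Catalytic hydrogenolysis of two aryl benzyl ethers, which are cleaved much faster than the hindered secondary C6–O1 bond of a 2-aryltetrahydropyran. The neutral aprotic solvent avoids solvolysis of the p-hydroxybenzylic ether and delivers the catechol without oxidant or base, and no stereocentre is touched.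

## Compound list

1 | zingerone, 4-(4-hydroxy-3-methoxyphenyl)butan-2-one | COc1cc(CCC(C)=O)ccc1O | starting material
2 | 4-[4-(benzyloxy)-3-methoxyphenyl]butan-2-one | COc1cc(CCC(C)=O)ccc1OCc1ccccc1 | intermediate
3 | 5-hydroxyvanillin, 3,4-dihydroxy-5-methoxybenzaldehyde | COc1cc(C=O)cc(O)c1O | starting material
4 | 3-hydroxy-5-methoxy-4-(methoxymethoxy)benzaldehyde | COCOc1c(O)cc(C=O)cc1OC | intermediate
5 | 3-(benzyloxy)-5-methoxy-4-(methoxymethoxy)benzaldehyde | COCOc1c(OC)cc(C=O)cc1OCc1ccccc1 | intermediate
6 | malonic acid | O=C(O)CC(=O)O | starting material
7 | (E)-3-[3-(benzyloxy)-5-methoxy-4-(methoxymethoxy)phenyl]prop-2-enoic acid | COCOc1c(OC)cc(/C=C/C(=O)O)cc1OCc1ccccc1 | intermediate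
8 | 3-[3-(benzyloxy)-5-methoxy-4-(methoxymethoxy)phenyl]propanoic acid | COCOc1c(OC)cc(CCC(=O)O)cc1OCc1ccccc1 | intermediate
9 | 3-[3-(benzyloxy)-5-methoxy-4-(methoxymethoxy)phenyl]-1-(imidazol-1-yl)propan-1-one | COCOc1c(OC)cc(CCC(=O)n2ccnc2)cc1OCc1ccccc1 | intermediate
10 | lithium 4-[4-(benzyloxy)-3-methoxyphenyl]but-1-en-2-olate | [Li+].C=C([O-])CCc1ccc(OCc2ccccc2)c(OC)c1 | intermediate
11 | 1-[4-(benzyloxy)-3-methoxyphenyl]-7-[3-(benzyloxy)-5-methoxy-4-(methoxymethoxy)phenyl]heptane-3,5-dione | COc1cc(CCC(=O)CC(=O)CCc2cc(OCc3ccccc3)c(OCOC)c(OC)c2)ccc1OCc1ccccc1 | intermediate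
12 | (3S,5S)-1-[4-(benzyloxy)-3-methoxyphenyl]-7-[3-(benzyloxy)-5-methoxy-4-(methoxymethoxy)phenyl]heptane-3,5-diol | COc1cc(CC[C@H](O)C[C@@H](O)CCc2cc(OCc3ccccc3)c(OCOC)c(OC)c2)ccc1OCc1ccccc1 | intermediate
13 | (3S,5S)-1-[4-(benzyloxy)-3-methoxyphenyl]-7-[3-(benzyloxy)-4-hydroxy-5-methoxyphenyl]heptane-3,5-diol | COc1cc(CC[C@H](O)C[C@@H](O)CCc2cc(OCc3ccccc3)c(O)c(OC)c2)ccc1OCc1ccccc1 | intermediate
14 | 2-(benzyloxy)-4-{(3S,5S)-7-[4-(benzyloxy)-3-methoxyphenyl]-3,5-dihydroxyheptylidene}-6-methoxycyclohexa-2,5-dien-1-one | COc1cc(CC[C@H](O)C[C@@H](O)CC=C2C=C(OCc3ccccc3)C(=O)C(OC)=C2)ccc1OCc1ccccc1 | intermediate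
15 | (2S,4R,6S)-2-{2-[4-(benzyloxy)-3-methoxyphenyl]ethyl}-6-[3-(benzyloxy)-4-hydroxy-5-methoxyphenyl]oxan-4-ol | COc1cc(CC[C@H]2C[C@@H](O)C[C@@H](c3cc(OCc4ccccc4)c(O)c(OC)c3)O2)ccc1OCc1ccccc1 | intermediate
16 | (2S,4R,6S)-2-(3,4-dihydroxy-5-methoxyphenyl)-6-[2-(4-hydroxy-3-methoxyphenyl)ethyl]oxan-4-ol | COc1cc(CC[C@H]2C[C@@H](O)C[C@@H](c3cc(O)c(O)c(OC)c3)O2)ccc1O | target

## Step count and least certain steps

Total step count: 9. Longest linear sequence: 8 steps (3, 4, 5, 7, 8, 11, 13, 15, 16, that is steps 2 to 9). Step 1 is the only branch.

**Step 8 (key step).**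
- *Risk.* The most likely failure is a second oxidation at C6–H once the phenol is regenerated, because the product is as easily oxidised as the substrate if closure is already fast on the silver surface. Next in likelihood are tautomerisation of the quinone methide to the conjugated vinylphenol, followed by ionisation of the now allylic hydroxyl, and intermolecular capture at higher concentration.
- *Fallback.* This sets out from 13 and oxidises the benzylic position fully on purpose. DDQ (2.2 equiv) in wet dioxane should carry the quinone methide manifold through two rounds to the C7 aryl ketone F1, which equilibrates with its six-membered hemiketal. Ionic reduction with Et3SiH and BF3·OEt2 in CH2Cl2 at −40 °C then passes through the cyclic oxocarbenium ion, takes up hydride axially, and returns to the route at 15. The O1–C6 disconnection is kept, but conjugate addition is replaced by reductive etherification, a known entry to cis-2,6-tetrahydropyrans.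

**Step 6.**
- *Risk.* Proton transfer from imidazole, from the product, or from the α-CH2 of the acylimidazole may outrun acylation. Enolate equilibration to the internal position and O-acylation may also lower the return.
- *Fallback.* This sets out from 2 and 5 and forms heptane C6–C7 instead of C4–C5. Ketone 2 is acetylated at its methyl group (NaH, EtOAc, THF) to the hexane-2,4-dione F2. Aldehyde 5 is reduced (NaBH4, MeOH) to the benzylic alcohol F3, which is converted by an Appel reaction (CBr4, PPh3, CH2Cl2, 0 °C) into the benzylic bromide F4. The dianion of F2 (NaH, then n-BuLi, THF, 0 °C) is alkylated at its terminal carbon by F4 and returns to the route at 11, by-passing steps 4 to 6.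

**Step 7.**
- *Risk.* The first reduction of a 1,3-diketone is normally highly selective. The likelier weakness is erosion of anti selectivity, or stalling, in the second reduction of this bulky substrate. Early loss of the acetal is harmless.
- *Fallback.* This sets out from 11 and hands the second centre to substrate control. The hydrogenation is interrupted after one equivalent of H2, at the stage of the two regioisomeric (S)-β-hydroxy ketones: the 5-hydroxy-3-ketone F5 and the 3-hydroxy-5-ketone F6 (heptane numbering of 12). The mixture is reduced with Me4NBH(OAc)3 in MeCN/AcOH at −20 °C (Evans–Saksena reduction), where intramolecular hydride delivery gives the 1,3-anti diol from either isomer. Both converge on 12, now isolated, and HCl in MeOH returns to the route at 13.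

**Step 2.**
- *Risk.* Discrimination between the two phenols may be incomplete, and double alkylation may occur, because the more acidic O4 is also the more crowded one.
- *Fallback.* This sets out from 3 and reverses the order by using nucleophilicity instead of acidity. The dianion (NaH, 2.2 equiv, DMSO) reacts with one equivalent of BnBr at the more basic, less delocalised O3 to give 3-(benzyloxy)-4-hydroxy-5-methoxybenzaldehyde F7. MOMCl and iPr2NEt then cap the remaining phenol and return to the route at 5, in the same number of steps.

**Step 9.**
- *Risk.* Competitive hydrogenolysis or acid-trace-induced ionisation of the C6–O1 bond may open the ring, since the para hydroxyl makes this benzylic ether unusually easy to ionise.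
- *Fallback.* This sets out from 15 and switches off that donation first. Ac2O, pyridine and DMAP give the diacetate F8. Hydrogenolysis (H2, Pd/C, EtOAc) removes both benzyl groups from the now less electron-rich system to give the debenzylated diacetate F9. Brief methanolysis (K2CO3, degassed MeOH, 0 °C, argon) returns to the route at 16.

## Further compounds

F1 | step 8 | (3R,5S)-7-[4-(benzyloxy)-3-methoxyphenyl]-1-[3-(benzyloxy)-4-hydroxy-5-methoxyphenyl]-3,5-dihydroxyheptan-1-one | COc1cc(CC[C@H](O)C[C@@H](O)CC(=O)c2cc(OCc3ccccc3)c(O)c(OC)c2)ccc1OCc1ccccc1
F2 | step 6 | 6-[4-(benzyloxy)-3-methoxyphenyl]hexane-2,4-dione | COc1cc(CCC(=O)CC(C)=O)ccc1OCc1ccccc1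
F3 | step 6 | [3-(benzyloxy)-5-methoxy-4-(methoxymethoxy)phenyl]methanol | COCOc1c(OC)cc(CO)cc1OCc1ccccc1
F4 | step 6 | 1-(benzyloxy)-5-(bromomethyl)-3-methoxy-2-(methoxymethoxy)benzene | COCOc1c(OC)cc(CBr)cc1OCc1ccccc1
F5 | step 7 | (5S)-1-[4-(benzyloxy)-3-methoxyphenyl]-7-[3-(benzyloxy)-5-methoxy-4-(methoxymethoxy)phenyl]-5-hydroxyheptan-3-one | COc1cc(CCC(=O)C[C@@H](O)CCc2cc(OCc3ccccc3)c(OCOC)c(OC)c2)ccc1OCc1ccccc1
F6 | step 7 | (5S)-7-[4-(benzyloxy)-3-methoxyphenyl]-1-[3-(benzyloxy)-5-methoxy-4-(methoxymethoxy)phenyl]-5-hydroxyheptan-3-one | COc1cc(CC[C@H](O)CC(=O)CCc2cc(OCc3ccccc3)c(OCOC)c(OC)c2)ccc1OCc1ccccc1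
F7 | step 2 | 3-(benzyloxy)-4-hydroxy-5-methoxybenzaldehyde | COc1cc(C=O)cc(OCc2ccccc2)c1O
F8 | step 9 | (2S,4R,6S)-2-[4-(acetyloxy)-3-(benzyloxy)-5-methoxyphenyl]-6-{2-[4-(benzyloxy)-3-methoxyphenyl]ethyl}oxan-4-yl acetate | COc1cc(CC[C@H]2C[C@@H](OC(C)=O)C[C@@H](c3cc(OCc4ccccc4)c(OC(C)=O)c(OC)c3)O2)ccc1OCc1ccccc1
F9 | step 9 | (2S,4R,6S)-2-[4-(acetyloxy)-3-hydroxy-5-methoxyphenyl]-6-[2-(4-hydroxy-3-methoxyphenyl)ethyl]oxan-4-yl acetate | COc1cc(CC[C@H]2C[C@@H](OC(C)=O)C[C@@H](c3cc(O)c(OC(C)=O)c(OC)c3)O2)ccc1O
A1 | alternative 1 | 2-{(2S)-2-[3,4-bis(benzyloxy)-5-methoxyphenyl]-2-[(tert-butyldimethylsilyl)oxy]ethyl}-2-{(2R)-4-[4-(benzyloxy)-3-methoxyphenyl]-2-hydroxybutyl}-1,3-dithiane | COc1cc(CC[C@@H](O)CC2(C[C@@H](c3cc(OCc4ccccc4)c(OCc4ccccc4)c(OC)c3)O[Si](C)(C)C(C)(C)C)SCCCS2)ccc1OCc1ccccc1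
A2 | alternative 1 | (R)-2-[3,4-bis(benzyloxy)-5-methoxyphenyl]oxirane | C1[C@@H](c2cc(OCc3ccccc3)c(OCc3ccccc3)c(OC)c2)O1
A3 | alternative 1 | (R)-2-{2-[4-(benzyloxy)-3-methoxyphenyl]ethyl}oxirane | COc1cc(CC[C@@H]2CO2)ccc1OCc1ccccc1
A4 | alternative 1 | 2-(tert-butyldimethylsilyl)-1,3-dithiane | CC(C)(C)[Si](C)(C)C1SCCCS1
A5 | alternative 2 | (2S,6S)-2-{2-[4-(benzyloxy)-3-methoxyphenyl]ethyl}-6-[3,4-bis(benzyloxy)-5-methoxyphenyl]oxan-4-one | COc1cc(CC[C@H]2CC(=O)C[C@@H](c3cc(OCc4ccccc4)c(OCc4ccccc4)c(OC)c3)O2)ccc1OCc1ccccc1
A6 | alternative 2 | (2R,6S)-2-{2-[4-(benzyloxy)-3-methoxyphenyl]ethyl}-6-[3,4-bis(benzyloxy)-5-methoxyphenyl]-4-methylidene-1,3-dioxane | C=C1C[C@@H](c2cc(OCc3ccccc3)c(OCc3ccccc3)c(OC)c2)O[C@@H](CCc2ccc(OCc3ccccc3)c(OC)c2)O1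
A7 | alternative 2 | (3S)-3-[3,4-bis(benzyloxy)-5-methoxyphenyl]-3-hydroxypropanoic acid | OC(=O)C[C@@H](c1cc(OCc2ccccc2)c(OCc2ccccc2)c(OC)c1)O
A8 | alternative 2 | 3-[4-(benzyloxy)-3-methoxyphenyl]propanal | COc1cc(CCC=O)ccc1OCc1ccccc1
A9 | alternative 3 | (2S,4R,6S)-2-{2-[4-(benzyloxy)-3-methoxyphenyl]ethyl}-6-[3,4-bis(benzyloxy)-5-methoxyphenyl]oxan-4-yl acetate | COc1cc(CC[C@H]2C[C@@H](OC(C)=O)C[C@@H](c3cc(OCc4ccccc4)c(OCc4ccccc4)c(OC)c3)O2)ccc1OCc1ccccc1
A10 | alternative 3 | (1S,3S)-7-[4-(benzyloxy)-3-methoxyphenyl]-1-[3,4-bis(benzyloxy)-5-methoxyphenyl]-5-oxo-1-[(triethylsilyl)oxy]heptan-3-yl acetate | COc1cc(CCC(=O)C[C@@H](OC(C)=O)C[C@@H](c2cc(OCc3ccccc3)c(OCc3ccccc3)c(OC)c2)O[Si](CC)(CC)CC)ccc1OCc1ccccc1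
A11 | alternative 3 | (3S)-3-[3,4-bis(benzyloxy)-5-methoxyphenyl]-3-[(triethylsilyl)oxy]propanal | O=CC[C@@H](c1cc(OCc2ccccc2)c(OCc2ccccc2)c(OC)c1)O[Si](CC)(CC)CC
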